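**Strategy**

Numbering: C1 lactone carbonyl, C2 its CH2, C3 hemiketal carbon, C4 methyl-bearing ring-fusion carbon, C5 dioxane CH2, C6 peroxide-bearing quaternary carbon, C8 side-chain methine. The route exploits the 1,3-relationship of the lactone oxygen on C4 and the peroxide oxygen on C6 across C5 in the 1,2-dioxane ring: both sites are stored as one oxetane oxygen. The key step closes that oxetane by forming C4–C5, a 4-exo-tet alkylation of an O-tert-alkyl lactate enolate (C4) by a primary iodide (C5) that creates quaternary C4 under control of C6. Perhydrolysis then opens the oxetane at C6 with inversion; the hydroperoxide adds to the C3 ketone and the freed C4 hydroxyl lactonises.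

Key step: step 8

Assumption: the ligand enantiomers named in steps 4 and 5 are taken to give the 8R and 6R senses required; if a first run shows the opposite sense, the antipodal ligand is used.

**Route**

Step 1
Reactants: 1 5-hexyn-1-ol; 2 benzyl chloride
Product: 4 (E)-5-methyl-7-phenylhept-5-en-1-ol, via alkenylalane 3 (not isolated)
Conditions: AlMe3 (3 equiv), Cp2ZrCl2 (0.25 equiv), CH2Cl2, 0 °C → rt; then 2, Pd(PPh3)4 (5 mol %), THF, rt; aq. HCl work-up
Reagents that add atoms: trimethylaluminium, C[Al](C)C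
Why: Zirconium-catalysed Negishi carboalumination adds Me–Al syn across the terminal alkyne (methyl to the internal carbon) after the hydroxyl is capped as its aluminium alkoxide, and palladium-catalysed cross-coupling of the alkenylalane with the benzyl halide proceeds with retention, which fixes the E trisubstituted olefin.

Step 2
Reactants: 4 (E)-5-methyl-7-phenylhept-5-en-1-ol
Product: 5 (E)-5-methyl-7-phenylhept-5-enal
Conditions: TEMPO (10 mol %), PhI(OAc)2, CH2Cl2, rt
Reagents that add atoms: none
Why: The oxoammonium-mediated oxidation stops at the aldehyde and should leave the trisubstituted olefin untouched.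

Step 3
Reactants: 5 (E)-5-methyl-7-phenylhept-5-enal; 6 1-(triphenylphosphoranylidene)propan-2-one
Product: 7 (3E,8E)-8-methyl-10-phenyldeca-3,8-dien-2-one
Conditions: CH2Cl2, 40 °C
Reagents that add atoms: none
Why: Wittig olefination with a stabilised ylide should give the E enone.

Step 4
Reactants: 7 (3E,8E)-8-methyl-10-phenyldeca-3,8-dien-2-one
Product: 8 (4R,8E)-4,8-dimethyl-10-phenyldec-8-en-2-one
Conditions: MeMgBr, CuBr·SMe2 (5 mol %), (R)-1-[(S)-2-(diphenylphosphino)ferrocenyl]ethyldicyclohexylphosphine (Josiphos, 6 mol %), t-BuOMe, −75 °C; aq. NH4Cl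
Reagents that add atoms: methylmagnesium bromide, C[Mg]Br
Why: Copper-catalysed asymmetric conjugate addition of a Grignard reagent to a linear methyl enone sets C8 by catalyst control, and the remote trisubstituted olefin is inert.

Step 5
Reactants: 8 (4R,8E)-4,8-dimethyl-10-phenyldec-8-en-2-one
Product: 9 (2R)-2-[(2R,6E)-2,6-dimethyl-8-phenyloct-6-en-1-yl]-2-methyloxirane
Conditions: Me3S(O)I, NaH, LaLi3[(R)-binaphtholate]3 (5 mol %), tris(2,4,6-trimethoxyphenyl)phosphine oxide (5 mol %), 5 Å MS, THF, rt
Reagents that add atoms: trimethylsulfoxonium iodide, C[S+](C)(C)=O.[I-]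
Why: Catalytic asymmetric Corey–Chaykovsky epoxidation of a methyl ketone delivers CH2 to one carbonyl face and sets C6 by catalyst control, and any C6 or C8 stereoisomer carried forward is a diastereomer that can be removed later by chromatography.

Step 6
Reactants: 9 (2R)-2-[(2R,6E)-2,6-dimethyl-8-phenyloct-6-en-1-yl]-2-methyloxirane; 10 methyl (S)-lactate
Product: 11 methyl (2S)-2-{[(2S,4R,8E)-1-hydroxy-2,4,8-trimethyl-10-phenyldec-8-en-2-yl]oxy}propanoate
Conditions: 10 (5 equiv), BF3·OEt2 (10 mol %), CH2Cl2, −40 → 0 °C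
Reagents that add atoms: none
Why: A Lewis-acid-activated 2,2-disubstituted epoxide is opened by an alcohol at the tertiary carbon in a borderline SN2 process, so the lactate oxygen should enter at C6 with inversion and release the primary C5 hydroxyl (the lactate centre is a spectator that step 8 erases).

Step 7
Reactants: 11 methyl (2S)-2-{[(2S,4R,8E)-1-hydroxy-2,4,8-trimethyl-10-phenyldec-8-en-2-yl]oxy}propanoate
Product: 12 methyl (2S)-2-{[(2S,4R,8E)-1-iodo-2,4,8-trimethyl-10-phenyldec-8-en-2-yl]oxy}propanoate
Conditions: I2, PPh3, imidazole, toluene, rt → 60 °C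
Reagents that add atoms: iodine, II
Why: Appel-type iodination converts the primary alcohol into the iodide, and since C6 carries no hydrogen, elimination cannot compete (11 is used promptly to avoid lactonisation onto the ester).

Step 8
Reactants: 12 methyl (2S)-2-{[(2S,4R,8E)-1-iodo-2,4,8-trimethyl-10-phenyldec-8-en-2-yl]oxy}propanoate
Product: 14 methyl (2R,4S)-4-[(2R,6E)-2,6-dimethyl-8-phenyloct-6-en-1-yl]-2,4-dimethyloxetane-2-carboxylate, via lithium enolate 13 (not isolated)
Conditions: LiN(i-Pr)2, THF, −78 °C → rt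
Reagents that add atoms: none
Why: The amide base removes the C4–H next to the ester to give lithium enolate 13 (chelated by the ether oxygen), whose carbon attacks C5 from the rear of the C–I bond in an intramolecular SN2 alkylation. The closest known reaction types are the carbanion C–C closures that give oxetanes from malonate- or sulfone-stabilised ethers bearing a leaving group, and the 4-exo-tet cycloalkylation of ester enolates to cyclobutane- and azetidine-carboxylates. The oxetane is closed in the 4-exo-tet mode, helped by the gem-disubstitution at C6 and by the absence of any hydrogen on C6 (no E2). The new quaternary stereocentre C4 is controlled by C6: in the closing ring the solvated enolate terminus, the larger group on trigonal C4, should lie on the face of the smaller C6 substituent (methyl) and away from the branched alkyl arm, giving the 2R,4S oxetane with the two ring methyl groups trans; the lactate configuration is erased in 13 and plays no part. The step needs C- over O-alkylation (favoured by the soft iodide and a lithium enolate in THF; O-closure would give a six-membered ketene acetal) and a useful facial preference, which rests only on the size difference at C6 and is the weak point; the C4 epimers are diastereomers and should be separable.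

Step 9
Reactants: 14 methyl (2R,4S)-4-[(2R,6E)-2,6-dimethyl-8-phenyloct-6-en-1-yl]-2,4-dimethyloxetane-2-carboxylate; 15 methyl acetate
Product: 16 methyl 3-{(2R,4S)-4-[(2R,6E)-2,6-dimethyl-8-phenyloct-6-en-1-yl]-2,4-dimethyloxetan-2-yl}-3-oxopropanoate
Conditions: 15, LiN(i-Pr)2, THF, −78 → −30 °C; AcOH quench
Reagents that add atoms: none
Why: Crossed Claisen condensation of lithiated methyl acetate with the non-enolisable oxetane ester should stop at the β-keto ester, which is held as its enolate until the quench, and the oxetane is stable to base.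

Step 10
Reactants: 16 methyl 3-{(2R,4S)-4-[(2R,6E)-2,6-dimethyl-8-phenyloct-6-en-1-yl]-2,4-dimethyloxetan-2-yl}-3-oxopropanoate
Product: 19 target cis-fused peroxy hemiketal γ-lactone (3R,4R,6R,8R,12E), via hydroperoxy keto ester 17 (not isolated), via dioxanol ester 18 (not isolated)
Conditions: H2O2 (anhydrous, in Et2O, 5 equiv), Me3SiOTf (0.3 equiv), Et2O, −78 → 0 °C; then PPTS (cat.), CH2Cl2, rt
Reagents that add atoms: hydrogen peroxide, OO
Why: Lewis-acid-mediated perhydrolysis of an oxetane should open the activated ring at the tertiary dialkyl carbon C6 (the C4–O bond is deactivated by the adjacent carbonyl) with inversion to the 6R hydroperoxide and the free C4 hydroxyl, after which the hydroperoxide adds to the C3 ketone (six-membered peroxy hemiketal) and the C4 hydroxyl lactonises onto the ester, the cis ring fusion fixing C3 under thermodynamic control.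

**Compound list**

1 | 5-hexyn-1-ol | C#CCCCCO | starting material
2 | benzyl chloride | ClCc1ccccc1 | starting material
3 | [(1E)-6-(dimethylalumanyloxy)-2-methylhex-1-en-1-yl]dimethylalumane | C/C(=C\[Al](C)C)CCCCO[Al](C)C | intermediate
4 | (E)-5-methyl-7-phenylhept-5-en-1-ol | C/C(=C\Cc1ccccc1)CCCCO | intermediate
5 | (E)-5-methyl-7-phenylhept-5-enal | C/C(=C\Cc1ccccc1)CCCC=O | intermediate
6 | 1-(triphenylphosphoranylidene)propan-2-one | CC(=O)C=P(c1ccccc1)(c1ccccc1)c1ccccc1 | starting material
7 | (3E,8E)-8-methyl-10-phenyldeca-3,8-dien-2-one | C/C(=C\Cc1ccccc1)CCC/C=C/C(C)=O | intermediate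
8 | (4R,8E)-4,8-dimethyl-10-phenyldec-8-en-2-one | C/C(=C\Cc1ccccc1)CCC[C@@H](C)CC(C)=O | intermediate
9 | (2R)-2-[(2R,6E)-2,6-dimethyl-8-phenyloct-6-en-1-yl]-2-methyloxirane | C/C(=C\Cc1ccccc1)CCC[C@@H](C)C[C@]1(C)CO1 | intermediate
10 | methyl (S)-lactate | C[C@H](O)C(=O)OC | starting material
11 | methyl (2S)-2-{[(2S,4R,8E)-1-hydroxy-2,4,8-trimethyl-10-phenyldec-8-en-2-yl]oxy}propanoate | C/C(=C\Cc1ccccc1)CCC[C@@H](C)C[C@@](C)(CO)O[C@@H](C)C(=O)OC | intermediate
12 | methyl (2S)-2-{[(2S,4R,8E)-1-iodo-2,4,8-trimethyl-10-phenyldec-8-en-2-yl]oxy}propanoate | C/C(=C\Cc1ccccc1)CCC[C@@H](C)C[C@@](C)(CI)O[C@@H](C)C(=O)OC | intermediate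
13 | lithium enolate of 12 (lithium 1-methoxy-2-alkoxyprop-1-en-1-olate) | C/C(=C\Cc1ccccc1)CCC[C@@H](C)C[C@@](C)(CI)OC(C)=C([O-])OC.[Li+] | intermediate
14 | methyl (2R,4S)-4-[(2R,6E)-2,6-dimethyl-8-phenyloct-6-en-1-yl]-2,4-dimethyloxetane-2-carboxylate | C/C(=C\Cc1ccccc1)CCC[C@@H](C)C[C@@]1(C)C[C@](C)(C(=O)OC)O1 | intermediate
15 | methyl acetate | CC(=O)OC | starting material
16 | methyl 3-{(2R,4S)-4-[(2R,6E)-2,6-dimethyl-8-phenyloct-6-en-1-yl]-2,4-dimethyloxetan-2-yl}-3-oxopropanoate | C/C(=C\Cc1ccccc1)CCC[C@@H](C)C[C@@]1(C)C[C@](C)(C(=O)CC(=O)OC)O1 | intermediate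
17 | methyl (4R,6R,8R,12E)-6-hydroperoxy-4-hydroxy-4,6,8,12-tetramethyl-3-oxo-14-phenyltetradec-12-enoate | C/C(=C\Cc1ccccc1)CCC[C@@H](C)C[C@@](C)(OO)C[C@@](C)(O)C(=O)CC(=O)OC | intermediate
18 | methyl 2-{(3R,4R,6R)-6-[(2R,6E)-2,6-dimethyl-8-phenyloct-6-en-1-yl]-3,4-dihydroxy-4,6-dimethyl-1,2-dioxan-3-yl}acetate | C/C(=C\Cc1ccccc1)CCC[C@@H](C)C[C@]1(C)C[C@@](C)(O)[C@@](O)(CC(=O)OC)OO1 | intermediate
19 | γ-lactone between the C3 acetic acid arm and the C4 oxygen of (3R,4R,6R)-6-[(2R,6E)-2,6-dimethyl-8-phenyloct-6-en-1-yl]-3,4-dihydroxy-4,6-dimethyl-1,2-dioxan-3-ylacetic acid (cis-fused peroxy hemiketal lactone) | C/C(=C\Cc1ccccc1)CCC[C@@H](C)C[C@]1(C)C[C@@]2(C)OC(=O)C[C@@]2(O)OO1 | target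

**Totals**

Total step count: 10. Longest linear sequence: 10 steps (from 1).

**Steps most likely to fail**

Step 8 (key step). What may go wrong: weak or reversed facial selection at trigonal C4 during ring closure, because the two groups on C6 differ little in size; slow displacement at the neopentyl-like C5 with decay of the enolate.

Step 10. What may go wrong: ionisation at C6 outrunning capture by H2O2 (erosion of the inversion, loss of a proton to an olefin, retro-Prins cleavage); binding of the Lewis acid by the β-keto ester; further addition of H2O2 at C3. Fallback: the perhydrolysis is moved one stage back and the peroxide is carried in masked form. It sets out from oxetane ester 14. Opening with Me3SiOTf/H2O2 gives methyl (2R,4R,6R,10E)-4-hydroperoxy-2-hydroxy-2,4,6,10-tetramethyl-12-phenyldodec-10-enoate F1. 2-Methoxypropene/PPTS ties the hydroperoxide and the C4 hydroxyl into methyl (5R,7R)-7-[(2R,6E)-2,6-dimethyl-8-phenyloct-6-en-1-yl]-3,3,5,7-tetramethyl-1,2,4-trioxepane-5-carboxylate F2. Claisen condensation with lithiated methyl acetate gives methyl 3-{(5R,7R)-7-[(2R,6E)-2,6-dimethyl-8-phenyloct-6-en-1-yl]-3,3,5,7-tetramethyl-1,2,4-trioxepan-5-yl}-3-oxopropanoate F3. Aqueous acetic acid removes the peroxyketal and releases hydroperoxy keto ester 17, where the route is rejoined (17 closes to 18 and then 19).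

Step 6. What may go wrong: a carbocation-like opening (partial loss of configuration at C6, hydride shift to an aldehyde) or attack at the CH2 terminus. Fallback: the ether is made on the oxygen of the tertiary alcohol, so that C6 is not substituted before step 10. It sets out from ketone 8. The antipodal catalyst of step 5, LaLi3[(S)-binaphtholate]3, gives (2S)-2-[(2R,6E)-2,6-dimethyl-8-phenyloct-6-en-1-yl]-2-methyloxirane F4. LiBr/AcOH in THF opens it at CH2 to (2S,4R,8E)-1-bromo-2,4,8-trimethyl-10-phenyldec-8-en-2-ol F5. Carbenoid O–H insertion (Rh2(OAc)4 or Cu(OTf)2) with methyl 2-diazopropanoate F6, made from methyl 2-methyl-3-oxobutanoate by deacylative diazo transfer, gives methyl 2-{[(2S,4R,8E)-1-bromo-2,4,8-trimethyl-10-phenyldec-8-en-2-yl]oxy}propanoate F7 (mixture at the propanoate carbon, which is erased on enolisation). LiN(i-Pr)2 then closes the ring with bromide as leaving group, and the route is rejoined at oxetane ester 14.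

Further compounds
F1 | step 10 | methyl (2R,4R,6R,10E)-4-hydroperoxy-2-hydroxy-2,4,6,10-tetramethyl-12-phenyldodec-10-enoate | C/C(=C\Cc1ccccc1)CCC[C@@H](C)C[C@@](C)(OO)C[C@@](C)(O)C(=O)OC
F2 | step 10 | methyl (5R,7R)-7-[(2R,6E)-2,6-dimethyl-8-phenyloct-6-en-1-yl]-3,3,5,7-tetramethyl-1,2,4-trioxepane-5-carboxylate | C/C(=C\Cc1ccccc1)CCC[C@@H](C)C[C@]1(C)C[C@](C)(C(=O)OC)OC(C)(C)OO1
F3 | step 10 | methyl 3-{(5R,7R)-7-[(2R,6E)-2,6-dimethyl-8-phenyloct-6-en-1-yl]-3,3,5,7-tetramethyl-1,2,4-trioxepan-5-yl}-3-oxopropanoate | C/C(=C\Cc1ccccc1)CCC[C@@H](C)C[C@]1(C)C[C@](C)(C(=O)CC(=O)OC)OC(C)(C)OO1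
F4 | step 6 | (2S)-2-[(2R,6E)-2,6-dimethyl-8-phenyloct-6-en-1-yl]-2-methyloxirane | C/C(=C\Cc1ccccc1)CCC[C@@H](C)C[C@@]1(C)CO1
F5 | step 6 | (2S,4R,8E)-1-bromo-2,4,8-trimethyl-10-phenyldec-8-en-2-ol | C/C(=C\Cc1ccccc1)CCC[C@@H](C)C[C@@](C)(CBr)O
F6 | step 6 | methyl 2-diazopropanoate | CC(=[N+]=[N-])C(=O)OC
F7 | step 6 | methyl 2-{[(2S,4R,8E)-1-bromo-2,4,8-trimethyl-10-phenyldec-8-en-2-yl]oxy}propanoate (both configurations at the propanoate carbon) | C/C(=C\Cc1ccccc1)CCC[C@@H](C)C[C@@](C)(CBr)OC(C)C(=O)OC
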